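**Retrosynthetic overview**
1. Target 17 comes from tetrabenzyl ether 16 by neutral hydrogenolysis. This keeps the 4'-OMe group and cannot scramble the 8-O-aryl pattern into the 6-O-aryl pattern.
2. Ring C of unit 2 (the apigenin half) comes from oxidative cyclisation of 2'-hydroxychalcone 14. The Cα–Cβ bond of 14 is the key fragment union, an intermolecular Claisen–Schmidt aldol of aldehyde 12 with acetophenone 2.
3. The diaryl ether comes from SNAr of 8-hydroxyflavone 10 on 4-fluorobenzaldehyde.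
4. The 8-OH comes from 8-Bpin, which comes from 8-I. The iodine is put on acetophenone 2 ortho to its chelated OH, so 8-substitution is fixed before ring C of unit 1 is closed.
5. Ring order: ring C of unit 1 is closed first (aldol of 3 with anisaldehyde, then I2/DMSO) and ring C of unit 2 last. All benzene rings are bought, and both acetophenones come from phloroacetophenone.

Assumption: the target has no stereocentre and its diaryl ether rotates freely, so it is achiral and there is no enantiomer to select. The only stereo-elements on the way are the E-alkenes of the two chalcones and transient racemic centres that are destroyed again.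

**Step 1**
Reactants: 1 2,4,6-trihydroxyacetophenone
Product: 2 1-[2,4-bis(benzyloxy)-6-hydroxyphenyl]ethan-1-one
Conditions: BnBr (2.1 equiv), K2CO3 (2.2 equiv), DMF, 60 °C
Reagents that add atoms: benzyl bromide, BrCc1ccccc1
Why: Williamson etherification, in which the para OH and one ortho OH are alkylated while the remaining ortho OH, hydrogen-bonded to the acetyl C=O, is too poor a nucleophile to react with two equivalents of halide.

**Step 2**
Reactants: 2 1-[2,4-bis(benzyloxy)-6-hydroxyphenyl]ethan-1-one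
Product: 3 1-[4,6-bis(benzyloxy)-2-hydroxy-3-iodophenyl]ethan-1-one
Conditions: NIS (1.05 equiv), DMF, 0 °C to rt, dark
Reagents that add atoms: N-iodosuccinimide, O=C1CCC(=O)N1I
Why: Electrophilic aromatic iodination goes to the less hindered position ortho to the free chelated phenol (flanked by OH and OBn, not by two OBn), the same preference as 6-iodination of 5-hydroxyflavones, and an HMBC correlation from the chelated OH to C–I confirms it.

**Step 3**
Reactants: 3 1-[4,6-bis(benzyloxy)-2-hydroxy-3-iodophenyl]ethan-1-one; 4 4-methoxybenzaldehyde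
Product: 6 (E)-1-[4,6-bis(benzyloxy)-2-hydroxy-3-iodophenyl]-3-(4-methoxyphenyl)prop-2-en-1-one, via aldol adduct 5 (not isolated)
Conditions: KOH (50% aq.), EtOH–THF, rt, 36 h; then 1 M HCl, 0 °C
Reagents that add atoms: none
Why: Claisen–Schmidt crossed aldol condensation between the only enolisable ketone and a non-enolisable aldehyde, where E1cB loss of water from the racemic adduct removes its stereocentre and gives the conjugated E-enone.

**Step 4**
Reactants: 6 (E)-1-[4,6-bis(benzyloxy)-2-hydroxy-3-iodophenyl]-3-(4-methoxyphenyl)prop-2-en-1-one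
Product: 8 5,7-bis(benzyloxy)-8-iodo-2-(4-methoxyphenyl)-4H-chromen-4-one, via flavanone 7 (not isolated)
Conditions: I2 (10 mol %), DMSO, 125 °C, 3 h; aq. Na2S2O3 work-up
Reagents that add atoms: none
Why: Iodine-catalysed oxidative cyclisation of a 2'-hydroxychalcone (oxa-Michael closure, then dehydrogenation with DMSO as terminal oxidant), in which only the single free phenol can close the ring, so the iodine must end at C8.

**Step 5**
Reactants: 8 5,7-bis(benzyloxy)-8-iodo-2-(4-methoxyphenyl)-4H-chromen-4-one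
Product: 9 5,7-bis(benzyloxy)-2-(4-methoxyphenyl)-8-(4,4,5,5-tetramethyl-1,3,2-dioxaborolan-2-yl)-4H-chromen-4-one
Conditions: HBpin (2 equiv), PdCl2(MeCN)2 (3 mol %), SPhos (12 mol %), Et3N (4 equiv), 1,4-dioxane, 90 °C
Reagents that add atoms: pinacolborane, [H]B1OC(C)(C)C(C)(C)O1
Why: Masuda-type palladium-catalysed borylation with a bulky biaryl phosphine, a system made for hindered electron-rich aryl halides that tolerates the chromenone carbonyl and the benzyl ethers.

**Step 6**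
Reactants: 9 5,7-bis(benzyloxy)-2-(4-methoxyphenyl)-8-(4,4,5,5-tetramethyl-1,3,2-dioxaborolan-2-yl)-4H-chromen-4-one
Product: 10 5,7-bis(benzyloxy)-8-hydroxy-2-(4-methoxyphenyl)-4H-chromen-4-one
Conditions: 30% aq. H2O2 (3 equiv), THF–pH 7 phosphate buffer, 0 °C to rt; aq. Na2S2O3
Reagents that add atoms: hydrogen peroxide, OO
Why: Oxidative ipso-hydroxylation of an aryl boronate (1,2-aryl shift from boron to oxygen) is regiospecific, and at neutral pH it leaves the flavone enone untouched.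

**Step 7**
Reactants: 10 5,7-bis(benzyloxy)-8-hydroxy-2-(4-methoxyphenyl)-4H-chromen-4-one; 11 4-fluorobenzaldehyde (1.5 equiv)
Product: 12 4-{[5,7-bis(benzyloxy)-2-(4-methoxyphenyl)-4-oxo-4H-chromen-8-yl]oxy}benzaldehyde
Conditions: K2CO3 (2 equiv), DMF, 100 °C, argon, 12 h
Reagents that add atoms: none
Why: Nucleophilic aromatic substitution (SNAr) of the para-formyl-activated fluoride by the only phenoxide present, which works for 2,6-dialkoxyphenols and meets no enolisable ketone because ring C is already closed.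

**Step 8**
Reactants: 12 4-{[5,7-bis(benzyloxy)-2-(4-methoxyphenyl)-4-oxo-4H-chromen-8-yl]oxy}benzaldehyde; 2 1-[2,4-bis(benzyloxy)-6-hydroxyphenyl]ethan-1-one (1.1 equiv)
Product: 14 5,7-bis(benzyloxy)-8-(4-{(E)-3-[2,4-bis(benzyloxy)-6-hydroxyphenyl]-3-oxoprop-1-en-1-yl}phenoxy)-2-(4-methoxyphenyl)-4H-chromen-4-one, via aldol adduct 13 (not isolated)
Conditions: KOH (50% aq.), EtOH–THF 1:1, rt, 48 h, argon; then 1 M HCl, 0 °C
Reagents that add atoms: none
Why: Intermolecular Claisen–Schmidt aldol condensation in which only 2 can enolise and only 12 carries an aldehyde, E1cB dehydration gives the E-enone, and the fully O-benzylated flavone can at worst open reversibly to a diketone that recloses through the same oxygen on acidification.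

**Step 9**
Reactants: 14 5,7-bis(benzyloxy)-8-(4-{(E)-3-[2,4-bis(benzyloxy)-6-hydroxyphenyl]-3-oxoprop-1-en-1-yl}phenoxy)-2-(4-methoxyphenyl)-4H-chromen-4-one
Product: 16 5,7-bis(benzyloxy)-8-{4-[5,7-bis(benzyloxy)-4-oxo-4H-chromen-2-yl]phenoxy}-2-(4-methoxyphenyl)-4H-chromen-4-one, via flavanone 15 (not isolated)
Conditions: I2 (10 mol %), DMSO, 125 °C, 3 h; aq. Na2S2O3 work-up
Reagents that add atoms: none
Why: This is the same iodine/DMSO oxidative cyclisation of a 2'-hydroxychalcone as in step 4, now closing ring C of unit 2, and the finished flavone, the diaryl ether and the benzyl ethers are inert to it.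

**Step 10**
Reactants: 16 5,7-bis(benzyloxy)-8-{4-[5,7-bis(benzyloxy)-4-oxo-4H-chromen-2-yl]phenoxy}-2-(4-methoxyphenyl)-4H-chromen-4-one
Product: 17 8-[4-(5,7-dihydroxy-4-oxo-4H-chromen-2-yl)phenoxy]-5,7-dihydroxy-2-(4-methoxyphenyl)-4H-chromen-4-one
Conditions: H2 (1 atm), 10% Pd/C, THF–MeOH 1:1, rt, stopped at full debenzylation
Reagents that add atoms: none
Why: Catalytic hydrogenolysis cleaves the four benzylic C–O bonds under neutral conditions, sparing the aryl methyl ether, the diaryl ether and the flavone C2=C3 bonds, and with no acid present no Wessely–Moser rearrangement can occur.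

**Compound list**
1 | 2,4,6-trihydroxyacetophenone (phloroacetophenone) | CC(=O)c1c(O)cc(O)cc1O | starting material
2 | 1-[2,4-bis(benzyloxy)-6-hydroxyphenyl]ethan-1-one | CC(=O)c1c(O)cc(OCc2ccccc2)cc1OCc1ccccc1 | intermediate
3 | 1-[4,6-bis(benzyloxy)-2-hydroxy-3-iodophenyl]ethan-1-one | CC(=O)c1c(O)c(I)c(OCc2ccccc2)cc1OCc1ccccc1 | intermediate
4 | 4-methoxybenzaldehyde (p-anisaldehyde) | COc1ccc(C=O)cc1 | starting material
5 | 1-[4,6-bis(benzyloxy)-2-hydroxy-3-iodophenyl]-3-hydroxy-3-(4-methoxyphenyl)propan-1-one (racemic aldol adduct, not isolated) | COc1ccc(C(O)CC(=O)c2c(O)c(I)c(OCc3ccccc3)cc2OCc2ccccc2)cc1 | intermediate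
6 | (E)-1-[4,6-bis(benzyloxy)-2-hydroxy-3-iodophenyl]-3-(4-methoxyphenyl)prop-2-en-1-one | COc1ccc(/C=C/C(=O)c2c(O)c(I)c(OCc3ccccc3)cc2OCc2ccccc2)cc1 | intermediate
7 | 5,7-bis(benzyloxy)-8-iodo-2-(4-methoxyphenyl)chroman-4-one (racemic flavanone, not isolated) | COc1ccc(C2CC(=O)c3c(OCc4ccccc4)cc(OCc4ccccc4)c(I)c3O2)cc1 | intermediate
8 | 5,7-bis(benzyloxy)-8-iodo-2-(4-methoxyphenyl)-4H-chromen-4-one | COc1ccc(-c2cc(=O)c3c(OCc4ccccc4)cc(OCc4ccccc4)c(I)c3o2)cc1 | intermediate
9 | 5,7-bis(benzyloxy)-2-(4-methoxyphenyl)-8-(4,4,5,5-tetramethyl-1,3,2-dioxaborolan-2-yl)-4H-chromen-4-one | COc1ccc(-c2cc(=O)c3c(OCc4ccccc4)cc(OCc4ccccc4)c(B4OC(C)(C)C(C)(C)O4)c3o2)cc1 | intermediate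
10 | 5,7-bis(benzyloxy)-8-hydroxy-2-(4-methoxyphenyl)-4H-chromen-4-one | COc1ccc(-c2cc(=O)c3c(OCc4ccccc4)cc(OCc4ccccc4)c(O)c3o2)cc1 | intermediate
11 | 4-fluorobenzaldehyde | O=Cc1ccc(F)cc1 | starting material
12 | 4-{[5,7-bis(benzyloxy)-2-(4-methoxyphenyl)-4-oxo-4H-chromen-8-yl]oxy}benzaldehyde | COc1ccc(-c2cc(=O)c3c(OCc4ccccc4)cc(OCc4ccccc4)c(Oc4ccc(C=O)cc4)c3o2)cc1 | intermediate
13 | 5,7-bis(benzyloxy)-8-(4-{3-[2,4-bis(benzyloxy)-6-hydroxyphenyl]-1-hydroxy-3-oxopropyl}phenoxy)-2-(4-methoxyphenyl)-4H-chromen-4-one (racemic aldol adduct, not isolated) | COc1ccc(-c2cc(=O)c3c(OCc4ccccc4)cc(OCc4ccccc4)c(Oc4ccc(C(O)CC(=O)c5c(O)cc(OCc6ccccc6)cc5OCc5ccccc5)cc4)c3o2)cc1 | intermediate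
14 | 5,7-bis(benzyloxy)-8-(4-{(E)-3-[2,4-bis(benzyloxy)-6-hydroxyphenyl]-3-oxoprop-1-en-1-yl}phenoxy)-2-(4-methoxyphenyl)-4H-chromen-4-one | COc1ccc(-c2cc(=O)c3c(OCc4ccccc4)cc(OCc4ccccc4)c(Oc4ccc(/C=C/C(=O)c5c(O)cc(OCc6ccccc6)cc5OCc5ccccc5)cc4)c3o2)cc1 | intermediate
15 | 5,7-bis(benzyloxy)-8-{4-[5,7-bis(benzyloxy)-4-oxochroman-2-yl]phenoxy}-2-(4-methoxyphenyl)-4H-chromen-4-one (racemic flavanone, not isolated) | COc1ccc(-c2cc(=O)c3c(OCc4ccccc4)cc(OCc4ccccc4)c(Oc4ccc(C5CC(=O)c6c(OCc7ccccc7)cc(OCc7ccccc7)cc6O5)cc4)c3o2)cc1 | intermediate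
16 | 5,7-bis(benzyloxy)-8-{4-[5,7-bis(benzyloxy)-4-oxo-4H-chromen-2-yl]phenoxy}-2-(4-methoxyphenyl)-4H-chromen-4-one | COc1ccc(-c2cc(=O)c3c(OCc4ccccc4)cc(OCc4ccccc4)c(Oc4ccc(-c5cc(=O)c6c(OCc7ccccc7)cc(OCc7ccccc7)cc6o5)cc4)c3o2)cc1 | intermediate
17 | 8-[4-(5,7-dihydroxy-4-oxo-4H-chromen-2-yl)phenoxy]-5,7-dihydroxy-2-(4-methoxyphenyl)-4H-chromen-4-one (CNP0295851.0, achiral) | COc1ccc(-c2cc(=O)c3c(O)cc(O)c(Oc4ccc(-c5cc(=O)c6c(O)cc(O)cc6o5)cc4)c3o2)cc1 | target

**Total step count:** 10.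
**Longest linear sequence:** 10 steps (1 to 17; compound 2 is used twice, in steps 2 and 8).

**Three steps most likely to fail**

Step 5 borylates iodide 8, which is electron-rich and flanked on both sides, so hydrodeiodination is the danger. The fallback reverses the polarity of the ether synthesis and does without the phenol. It sets out from 8 and comes back at 12. Iodide 8 serves as the electrophile in an Ullmann-type O-arylation of purchased 4-hydroxybenzaldehyde (CuI, picolinic acid, K3PO4, DMSO, 100 °C). This gives 12 directly, so 9 and 10 are bypassed and no compound outside the list is made (F0).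

Step 4 heats iodochalcone 6 with I2/DMSO, and the activated iodophenol may lose or scramble its iodine before ring closure. The fallback closes ring C first and iodinates afterwards. It sets out from 2 and comes back at 8.
- Acetophenone 2 is condensed with 4 (KOH, EtOH–THF) to (E)-1-[2,4-bis(benzyloxy)-6-hydroxyphenyl]-3-(4-methoxyphenyl)prop-2-en-1-one F1.
- I2/DMSO converts this into 5,7-bis(benzyloxy)-2-(4-methoxyphenyl)-4H-chromen-4-one F2.
- Electrophilic iodination with I2/CF3CO2Ag in CH2Cl2 attacks C8 of the fully O-alkylated ring A and gives 8. Any 6-iodo isomer is removed by crystallisation, and the regiochemistry is checked by HMBC.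

Step 8 is the aldol union, where long contact of flavone aldehyde 12 with hydroxide, poor solubility or a Cannizzaro reaction could hurt. The fallback moves the union to the carboxylic acid level as a crossed Claisen condensation, so neither hydroxide nor a later oxidation is needed. It sets out from 12 and comes back at 16, bypassing 14.
- Pinnick oxidation (NaClO2, NaH2PO4, 2-methylbut-2-ene, t-BuOH–THF–H2O) gives 4-{[5,7-bis(benzyloxy)-2-(4-methoxyphenyl)-4-oxo-4H-chromen-8-yl]oxy}benzoic acid F3.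
- (COCl)2 with catalytic DMF in CH2Cl2 gives 4-{[5,7-bis(benzyloxy)-2-(4-methoxyphenyl)-4-oxo-4H-chromen-8-yl]oxy}benzoyl chloride F4.
- F4 is added at −78 °C to 2 that has been deprotonated twice with LiHMDS (3 equiv, THF). This gives 1-[2,4-bis(benzyloxy)-6-hydroxyphenyl]-3-(4-{[5,7-bis(benzyloxy)-2-(4-methoxyphenyl)-4-oxo-4H-chromen-8-yl]oxy}phenyl)propane-1,3-dione F5.
- Catalytic p-TsOH in toluene at 90 °C cyclodehydrates F5 to 16.

**Further compounds**
F1 | step 4 | (E)-1-[2,4-bis(benzyloxy)-6-hydroxyphenyl]-3-(4-methoxyphenyl)prop-2-en-1-one | COc1ccc(/C=C/C(=O)c2c(O)cc(OCc3ccccc3)cc2OCc2ccccc2)cc1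
F2 | step 4 | 5,7-bis(benzyloxy)-2-(4-methoxyphenyl)-4H-chromen-4-one | COc1ccc(-c2cc(=O)c3c(OCc4ccccc4)cc(OCc4ccccc4)cc3o2)cc1
F0 | step 5 | none | none
F3 | step 8 | 4-{[5,7-bis(benzyloxy)-2-(4-methoxyphenyl)-4-oxo-4H-chromen-8-yl]oxy}benzoic acid | COc1ccc(-c2cc(=O)c3c(OCc4ccccc4)cc(OCc4ccccc4)c(Oc4ccc(C(=O)O)cc4)c3o2)cc1
F4 | step 8 | 4-{[5,7-bis(benzyloxy)-2-(4-methoxyphenyl)-4-oxo-4H-chromen-8-yl]oxy}benzoyl chloride | COc1ccc(-c2cc(=O)c3c(OCc4ccccc4)cc(OCc4ccccc4)c(Oc4ccc(C(=O)Cl)cc4)c3o2)cc1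
F5 | step 8 | 1-[2,4-bis(benzyloxy)-6-hydroxyphenyl]-3-(4-{[5,7-bis(benzyloxy)-2-(4-methoxyphenyl)-4-oxo-4H-chromen-8-yl]oxy}phenyl)propane-1,3-dione | COc1ccc(-c2cc(=O)c3c(OCc4ccccc4)cc(OCc4ccccc4)c(Oc4ccc(C(=O)CC(=O)c5c(O)cc(OCc6ccccc6)cc5OCc5ccccc5)cc4)c3o2)cc1
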